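**Retrosynthetic overview**
1. The aryl ether is cut at C11–O (Mitsunobu reaction with umbelliferone, last step); the 6-acetate is carried from step 9.
2. Ring A (C1–C5, C10) is a 2,2-dimethylcyclohexanone: the C3 carbonyl lies between the gem-dimethyl carbon C4 and the ring-fusion methine C5. This is the retron of a semipinacol shift of C5 from C3 to an exocyclic C4 cation, so ring A is traced back to the cyclopentanol of a trans-hydrindane that carries an isopropenyl group on C3.
3. Ring B is opened at C7=C8 (ring-closing metathesis), then at C5–C6 (anti aldol with acrolein) and at C9–C10 (Hosomi–Sakurai addition to 3-methylcyclopent-2-enone, which makes the quaternary carbon).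
4. Order of ring formation: the five-membered ring is bought, ring B is closed in step 7, ring A arises by ring enlargement in step 10, the coumarin is bought. Absolute configuration comes from a Sharpless kinetic resolution (step 6).

Key step: step 10

Assumption: atoms carry drimane numbers (ring A = C1–C5 and C10, ring B = C5–C10, C11 = the CH2O carbon); compounds 7, 9 and 10 are racemic and are drawn as the enantiomer that step 6 retains.

Step 1
Reactants: 1 but-2-yn-1-ol
Product: 3 (Z)-3-iodobut-2-en-1-ol, via sodium alkenylaluminate 2 (not isolated)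
Conditions: NaAlH2(OCH2CH2OMe)2, THF, 0 °C; then I2, −78 °C to 0 °C
Reagents that add atoms: iodine, II
Why: Hydroxyl-directed trans-hydroalumination of the propargylic alcohol puts aluminium on the distal alkyne carbon in a five-membered aluminate, and iodinolysis of the carbon–aluminium bond with retention should give the (Z)-vinyl iodide (hydroalumination–iodination).

Step 2
Reactants: 3 (Z)-3-iodobut-2-en-1-ol
Product: 4 (Z)-tert-butyl[(3-iodobut-2-en-1-yl)oxy]diphenylsilane
Conditions: t-BuPh2SiCl, imidazole, DMF, rt
Reagents that add atoms: tert-butyl(chloro)diphenylsilane, CC(C)(C)[Si](Cl)(c1ccccc1)c1ccccc1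
Why: Silylation of the primary alcohol (silyl ether protection) masks the C11 oxygen for the organometallic steps that follow.

Step 3
Reactants: 4 (Z)-tert-butyl[(3-iodobut-2-en-1-yl)oxy]diphenylsilane
Product: 5 (Z)-tert-butyl{[3-methyl-4-(trimethylsilyl)but-2-en-1-yl]oxy}diphenylsilane
Conditions: Me3SiCH2MgCl, Pd(PPh3)4 (5 mol%), THF, rt to 50 °C
Reagents that add atoms: (trimethylsilyl)methylmagnesium chloride, C[Si](C)(C)C[Mg]Cl
Why: Kumada cross-coupling of the vinyl iodide with the silylmethyl Grignard reagent proceeds with retention of alkene geometry and should give the allylsilane.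

Step 4
Reactants: 5 (Z)-tert-butyl{[3-methyl-4-(trimethylsilyl)but-2-en-1-yl]oxy}diphenylsilane; 6 3-methylcyclopent-2-en-1-one
Product: 7 racemic trimethylsilyl enol ether of 3-methyl-3-[1-(tert-butyldiphenylsilyloxy)-3-methylbut-3-en-2-yl]cyclopentanone
Conditions: HNTf2 (5 mol%, forms Me3SiNTf2 in the flask), CH2Cl2, −78 °C, non-aqueous work-up
Reagents that add atoms: none
Why: Hosomi–Sakurai conjugate allylation under silyl triflimide catalysis, in which the γ-carbon of the allylsilane (the future C9) attacks the enone β-carbon anti to silicon through an open synclinal transition state with the allyl π system over the enone and the silyloxymethyl arm turned away from the ring, which should set C9 relative to the new quaternary carbon C10, while silyl transfer to the enolate oxygen fixes the enolate position towards C5.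

Step 5
Reactants: 7 racemic trimethylsilyl enol ether; 8 acrolein
Product: 10 racemic anti aldol 2-(1-hydroxyprop-2-en-1-yl)-3-methyl-3-[1-(tert-butyldiphenylsilyloxy)-3-methylbut-3-en-2-yl]cyclopentan-1-one, via dibutylboron enolate 9 (not isolated)
Conditions: n-Bu2BOTf, CH2Cl2, 0 °C; then 8, −78 °C; pH 7 buffer, MeOH, H2O2, 0 °C
Reagents that add atoms: none
Why: Silicon-to-boron exchange keeps the enolate position, and the boron aldol addition through a closed Zimmerman–Traxler transition state of the (E)-configured cyclic enolate should give the anti aldol, the aldehyde adding to the enolate face opposite to the branched C9 substituent on the neighbouring quaternary carbon, which sets C5 (C6 chain cis to the methyl group) and C6.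

Step 6
Reactants: 10 racemic anti aldol
Product: 11 (2R,3S)-2-[(1R)-1-hydroxyprop-2-en-1-yl]-3-methyl-3-[(2R)-1-(tert-butyldiphenylsilyloxy)-3-methylbut-3-en-2-yl]cyclopentan-1-one
Conditions: Ti(OiPr)4, D-(−)-diisopropyl tartrate, t-BuOOH (0.6 equiv), 4 Å molecular sieves, CH2Cl2, −20 °C, stopped near 55% conversion
Reagents that add atoms: none
Why: Sharpless kinetic resolution of the secondary vinyl carbinol, in which the D-tartrate catalyst should epoxidise the unwanted enantiomer faster and leave 11 unreacted, so that the C6 carbinol centre fixes the absolute configuration of all four stereocentres.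

Step 7
Reactants: 11 resolved aldol
Product: 12 (3aS,4R,7R,7aR)-4-[(tert-butyldiphenylsilyloxy)methyl]-7-hydroxy-3a,5-dimethyl-2,3,3a,4,7,7a-hexahydro-1H-inden-1-one
Conditions: second-generation Grubbs catalyst (5 mol%), CH2Cl2, 40 °C
Reagents that add atoms: none
Why: Ring-closing metathesis between the vinyl carbinol and the isopropenyl group should close ring B with the trisubstituted C7=C8 bond, and the trans ring fusion follows from the trans arrangement of the two chains set in step 5, with no base present to epimerise C5.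

Step 8
Reactants: 12 trans-hydrindanone
Product: 13 (1R,3aS,4R,7R,7aR)-4-[(tert-butyldiphenylsilyloxy)methyl]-3a,5-dimethyl-1-(prop-1-en-2-yl)-2,3,3a,4,7,7a-hexahydro-1H-indene-1,7-diol
Conditions: isopropenylmagnesium bromide (3 equiv), CeCl3 (3 equiv), THF, −78 °C; aq. NH4Cl
Reagents that add atoms: isopropenylmagnesium bromide, CC(=C)[Mg]Br
Why: 1,2-Addition of the weakly basic organocerium reagent to the hindered, enolisable ketone should occur anti to the angular methyl group to give mainly the epimer drawn, and the carbinol configuration does not matter because C3 becomes a carbonyl carbon in step 10.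

Step 9
Reactants: 13 diol
Product: 14 (1R,3aS,4R,7R,7aR)-4-[(tert-butyldiphenylsilyloxy)methyl]-1-hydroxy-3a,5-dimethyl-1-(prop-1-en-2-yl)-2,3,3a,4,7,7a-hexahydro-1H-inden-7-yl acetate
Conditions: Ac2O, pyridine, DMAP (cat.), CH2Cl2, 0 °C
Reagents that add atoms: acetic anhydride, CC(=O)OC(C)=O
Why: DMAP-catalysed acylation should take the secondary allylic hydroxyl and leave the tertiary carbinol, which installs the acetate of the target and removes a hydroxyl that could trap the cation of the next step.

Step 10
Reactants: 14 tertiary isopropenyl carbinol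
Product: 15 (1R,4R,4aS,8aS)-1-[(tert-butyldiphenylsilyloxy)methyl]-2,5,5,8a-tetramethyl-6-oxo-1,4,4a,5,6,7,8,8a-octahydronaphthalen-4-yl acetate
Conditions: N,N′-bis(3,5-di-tert-butylsalicylidene)-1,2-cyclohexanediaminocobalt (divalent cobalt, 5 mol%), N-fluoro-2,4,6-trimethylpyridinium tetrafluoroborate (1.5 equiv), PhSiH3 (1.5 equiv), acetone, 0 °C to rt
Reagents that add atoms: none
Why: The cobalt hydride formed from the cobalt complex, the N-fluoropyridinium oxidant and PhSiH3 should transfer a hydrogen atom to the terminal carbon of the isopropenyl group, and the tertiary C4 radical is then oxidised through an alkylcobalt species to the 2-propyl cation next to the carbinol carbon C3 (radical-polar crossover). The C3–C5 bond then shifts to C4 while the hydroxyl oxygen becomes the C3 carbonyl, so the cyclopentane grows by one atom into ring A with the ketone and the gem-dimethyl quaternary carbon in place; the closest known reaction type is the hydrogen-atom-transfer-initiated (or acid-promoted) semipinacol ring enlargement of 1-(alk-1-en-2-yl)cycloalkanols to 2,2-dialkylcycloalkanones. No ring is closed by cyclisation: ring A arises by a 1,2-alkyl shift that enlarges the five-membered ring to six. No new stereocentre is made: C5 migrates with retention, so the trans fusion set earlier is carried into the decalin, and the C3 carbinol centre is erased, so both C3 epimers of 14 converge on 15. The step needs hydrogen-atom transfer to the 1,1-disubstituted alkene and not to the trisubstituted C7=C8 bond, which the higher reactivity of terminal 1,1-disubstituted alkenes should secure. It also needs migration of C5 and not of C2, which the higher migratory aptitude of the tertiary ring-fusion carbon over the CH2 group and the relief of trans-hydrindane strain should secure.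

Step 11
Reactants: 15 silyl ether
Product: 16 (1R,4R,4aS,8aS)-1-(hydroxymethyl)-2,5,5,8a-tetramethyl-6-oxo-1,4,4a,5,6,7,8,8a-octahydronaphthalen-4-yl acetate
Conditions: HF·pyridine, pyridine, THF, 0 °C to rt
Reagents that add atoms: none
Why: Fluoride cleavage of the primary silyl ether under buffered conditions should leave the acetate, the ketone and the allylic system untouched (desilylation).

Step 12
Reactants: 16 primary alcohol; 17 7-hydroxy-2H-chromen-2-one (umbelliferone)
Product: 18 target, (1R,4R,4aS,8aS)-2,5,5,8a-tetramethyl-6-oxo-1-{[(2-oxo-2H-chromen-7-yl)oxy]methyl}-1,4,4a,5,6,7,8,8a-octahydronaphthalen-4-yl acetate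
Conditions: PPh3, diisopropyl azodicarboxylate, THF, 0 °C to rt
Reagents that add atoms: none
Why: Mitsunobu etherification, in which the acidic phenol (pKa about 8) displaces the activated primary hydroxyl at C11 by SN2 without touching a stereocentre, should complete the aryl ether.

**Compound list**
1 | but-2-yn-1-ol | CC#CCO | starting material
2 | sodium 2,2-bis(2-methoxyethoxy)-3-methyl-2,5-dihydro-1,2-oxaaluminol-2-uide (cyclic alkenylaluminate) | [Na+].CC1=CCO[Al-]1(OCCOC)OCCOC | intermediate
3 | (Z)-3-iodobut-2-en-1-ol | C/C(I)=C/CO | intermediate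
4 | (Z)-tert-butyl[(3-iodobut-2-en-1-yl)oxy]diphenylsilane | C/C(I)=C/CO[Si](c1ccccc1)(c1ccccc1)C(C)(C)C | intermediate
5 | (Z)-tert-butyl{[3-methyl-4-(trimethylsilyl)but-2-en-1-yl]oxy}diphenylsilane | C/C(C[Si](C)(C)C)=C/CO[Si](c1ccccc1)(c1ccccc1)C(C)(C)C | intermediate
6 | 3-methylcyclopent-2-en-1-one | CC1=CC(=O)CC1 | starting material
7 | ({(3S)-3-methyl-3-[(2R)-1-(tert-butyldiphenylsilyloxy)-3-methylbut-3-en-2-yl]cyclopent-1-en-1-yl}oxy)trimethylsilane, racemic | C[Si](C)(C)OC1=C[C@@](C)(CC1)[C@H](CO[Si](c2ccccc2)(c2ccccc2)C(C)(C)C)C(C)=C | intermediate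
8 | acrolein (prop-2-enal) | C=CC=O | starting material
9 | dibutyl({(3S)-3-methyl-3-[(2R)-1-(tert-butyldiphenylsilyloxy)-3-methylbut-3-en-2-yl]cyclopent-1-en-1-yl}oxy)borane, racemic | CCCCB(CCCC)OC1=C[C@@](C)(CC1)[C@H](CO[Si](c2ccccc2)(c2ccccc2)C(C)(C)C)C(C)=C | intermediate
10 | racemate of 11 (anti aldol; C6 chain cis to the ring methyl group) | O[C@H](C=C)[C@@H]1C(=O)CC[C@@]1(C)[C@H](CO[Si](c2ccccc2)(c2ccccc2)C(C)(C)C)C(C)=C | intermediate
11 | (2R,3S)-2-[(1R)-1-hydroxyprop-2-en-1-yl]-3-methyl-3-[(2R)-1-(tert-butyldiphenylsilyloxy)-3-methylbut-3-en-2-yl]cyclopentan-1-one, single enantiomer | O[C@H](C=C)[C@@H]1C(=O)CC[C@@]1(C)[C@H](CO[Si](c2ccccc2)(c2ccccc2)C(C)(C)C)C(C)=C | intermediate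
12 | (3aS,4R,7R,7aR)-4-[(tert-butyldiphenylsilyloxy)methyl]-7-hydroxy-3a,5-dimethyl-2,3,3a,4,7,7a-hexahydro-1H-inden-1-one (trans-fused) | O[C@@H]1C=C(C)[C@@H](CO[Si](c3ccccc3)(c3ccccc3)C(C)(C)C)[C@]2(C)CCC(=O)[C@@H]12 | intermediate
13 | (1R,3aS,4R,7R,7aR)-4-[(tert-butyldiphenylsilyloxy)methyl]-3a,5-dimethyl-1-(prop-1-en-2-yl)-2,3,3a,4,7,7a-hexahydro-1H-indene-1,7-diol | O[C@@H]1C=C(C)[C@@H](CO[Si](c3ccccc3)(c3ccccc3)C(C)(C)C)[C@]2(C)CC[C@](O)(C(C)=C)[C@@H]12 | intermediate
14 | (1R,3aS,4R,7R,7aR)-4-[(tert-butyldiphenylsilyloxy)methyl]-1-hydroxy-3a,5-dimethyl-1-(prop-1-en-2-yl)-2,3,3a,4,7,7a-hexahydro-1H-inden-7-yl acetate | CC(=O)O[C@@H]1C=C(C)[C@@H](CO[Si](c3ccccc3)(c3ccccc3)C(C)(C)C)[C@]2(C)CC[C@](O)(C(C)=C)[C@@H]12 | intermediate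
15 | (1R,4R,4aS,8aS)-1-[(tert-butyldiphenylsilyloxy)methyl]-2,5,5,8a-tetramethyl-6-oxo-1,4,4a,5,6,7,8,8a-octahydronaphthalen-4-yl acetate (trans-decalin) | CC(=O)O[C@@H]1C=C(C)[C@@H](CO[Si](c3ccccc3)(c3ccccc3)C(C)(C)C)[C@]2(C)CCC(=O)C(C)(C)[C@@H]12 | intermediate
16 | (1R,4R,4aS,8aS)-1-(hydroxymethyl)-2,5,5,8a-tetramethyl-6-oxo-1,4,4a,5,6,7,8,8a-octahydronaphthalen-4-yl acetate | CC(=O)O[C@@H]1C=C(C)[C@@H](CO)[C@]2(C)CCC(=O)C(C)(C)[C@@H]12 | intermediate
17 | 7-hydroxy-2H-chromen-2-one (umbelliferone) | Oc1ccc2ccc(=O)oc2c1 | starting material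
18 | (1R,4R,4aS,8aS)-2,5,5,8a-tetramethyl-6-oxo-1-{[(2-oxo-2H-chromen-7-yl)oxy]methyl}-1,4,4a,5,6,7,8,8a-octahydronaphthalen-4-yl acetate (drimane numbering 5S,6R,9R,10S) | CC(=O)O[C@@H]1C=C(C)[C@@H](COc2ccc3ccc(=O)oc3c2)[C@]2(C)CCC(=O)C(C)(C)[C@@H]12 | target

**Step count**
Total: 12 steps. Longest linear sequence: 12 steps (steps 1–12; compounds 6, 8 and 17 are bought).

**Three steps most likely to fail**

Step 4 (Hosomi–Sakurai addition). Rotamer control in the open transition state may be lost, so that the C9 epimer forms. The bond between two congested carbons may also form so slowly that protodesilylation of the silane wins. The fallback sets out from 5 and comes back at 7. Silane 5 is added, under the same HNTf2 catalysis, to unsubstituted cyclopent-2-en-1-one, an unhindered and well-known acceptor, to give the trimethylsilyl enol ether F1. Saegusa–Ito oxidation with Pd(OAc)2 in MeCN turns it into the 3-substituted cyclopent-2-enone F2. Me2CuLi with Me3SiCl in THF at −78 °C then builds the quaternary carbon by methyl delivery to the enone face anti to the silyloxymethyl arm, in the conformer that has the C9 hydrogen eclipsed with the ring double bond (allylic-strain control). The enolate is silylated in the flask and gives 7.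

Step 10 (ring enlargement). The C4 radical may take up a second hydrogen atom (net hydrogenation of the isopropenyl group), or the cation may be closed by the hydroxyl oxygen to an epoxide or lose a proton, all in competition with the 1,2-shift. The fallback sets out from 12 and comes back at 15. 2-Lithio-2-(methylselanyl)propane (from 2,2-bis(methylselanyl)propane and n-BuLi, THF, −78 °C) is added to ketone 12 to give the β-hydroxy selenide F3. Acetylation (Ac2O, pyridine, DMAP) gives the monoacetate F4. AgBF4 on alumina in CH2Cl2 makes selenium a leaving group, and the same shift of C5 to the tertiary C4 centre gives 15. This is the known ring enlargement of cyclic ketones through β-hydroxy selenides, a Tiffeneau–Demjanov-type process.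

Step 7 (ring-closing metathesis). Ruthenium hydride species may isomerise the free allylic alcohol to the saturated ethyl ketone, closure onto the hindered 1,1-disubstituted alkene may be slow, or the strained trans-fused ketone may epimerise at C5. The fallback sets out from 11 and comes back at 14. The isopropenyl group is added first (isopropenylmagnesium bromide, CeCl3, THF, −78 °C) to the monocyclic ketone 11 to give the diol F5. Acetylation of the secondary hydroxyl gives the acetate F6. Ring-closing metathesis of this allylic acetate (second-generation Grubbs catalyst) then closes ring B after the epimerisable ketone is gone and gives 14.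

**Further compounds**
F1 | step 4 | trimethylsilyl enol ether of 3-[1-(tert-butyldiphenylsilyloxy)-3-methylbut-3-en-2-yl]cyclopentanone (racemic, both ring epimers) | C[Si](C)(C)OC1=CC(CC1)[C@H](CO[Si](c2ccccc2)(c2ccccc2)C(C)(C)C)C(C)=C
F2 | step 4 | 3-[1-(tert-butyldiphenylsilyloxy)-3-methylbut-3-en-2-yl]cyclopent-2-en-1-one (racemic) | O=C1C=C(CC1)[C@H](CO[Si](c2ccccc2)(c2ccccc2)C(C)(C)C)C(C)=C
F3 | step 10 | (1R,3aS,4R,7R,7aR)-4-[(tert-butyldiphenylsilyloxy)methyl]-3a,5-dimethyl-1-[2-(methylselanyl)propan-2-yl]-2,3,3a,4,7,7a-hexahydro-1H-indene-1,7-diol | O[C@@H]1C=C(C)[C@@H](CO[Si](c3ccccc3)(c3ccccc3)C(C)(C)C)[C@]2(C)CC[C@](O)(C(C)(C)[Se]C)[C@@H]12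
F4 | step 10 | 7-acetate of F3 | CC(=O)O[C@@H]1C=C(C)[C@@H](CO[Si](c3ccccc3)(c3ccccc3)C(C)(C)C)[C@]2(C)CC[C@](O)(C(C)(C)[Se]C)[C@@H]12
F5 | step 7 | (1R,2R,3S)-2-[(1R)-1-hydroxyprop-2-en-1-yl]-3-methyl-3-[(2R)-1-(tert-butyldiphenylsilyloxy)-3-methylbut-3-en-2-yl]-1-(prop-1-en-2-yl)cyclopentan-1-ol | O[C@H](C=C)[C@@H]1[C@@](O)(C(C)=C)CC[C@@]1(C)[C@H](CO[Si](c2ccccc2)(c2ccccc2)C(C)(C)C)C(C)=C
F6 | step 7 | acetate of F5 at the secondary allylic hydroxyl | CC(=O)O[C@H](C=C)[C@@H]1[C@@](O)(C(C)=C)CC[C@@]1(C)[C@H](CO[Si](c2ccccc2)(c2ccccc2)C(C)(C)C)C(C)=C
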